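The ring is numbered C1(OBz)–C2=C3–C4(OBz)–C5(OH)(CH2OH)–C6(OH). It is cut at C1–C2 and at C4–C5, the bond to the fully substituted C5. This leaves a four-carbon fragment from D-tartrate (C1, C6, C5, CH2OH) and a three-carbon (Z)-β-metallated acrylate (C2, C3, C4). In one pot the alkenyl Grignard adds to the tartrate half-aldehyde and the dioxolane ester enolate then closes the ring by Claisen acylation, a [3+3] annulation. The step exploits the cis C5/C6 diol held in a dioxolane ring: closure can only be cis-fused, which fixes quaternary C5. Both benzoate carbinols are set later by reduction of the enedione.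

Key step: step 3

Remark: compounds 1 and 4 are taken as catalogue chemicals. The key step is a one-flask sequence with two reagent additions.

Step 1
Reactants: 1 dimethyl (4S,5S)-2,2-dimethyl-1,3-dioxolane-4,5-dicarboxylate (dimethyl 2,3-O-isopropylidene-D-tartrate)
Product: 2 methyl (4S,5R)-5-(hydroxymethyl)-2,2-dimethyl-1,3-dioxolane-4-carboxylate
Conditions: NaBH4 (0.6 equiv), MeOH, 0 °C
Reagents that add atoms: none
Why: Ester reduction with limiting NaBH4 in methanol should stop largely at the mono-alcohol, and since the two esters are equivalent by the C2 axis a single compound results and no stereocentre is touched.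

Step 2
Reactants: 2 methyl (4S,5R)-5-(hydroxymethyl)-2,2-dimethyl-1,3-dioxolane-4-carboxylate
Product: 3 methyl (4S,5S)-5-formyl-2,2-dimethyl-1,3-dioxolane-4-carboxylate
Conditions: Dess–Martin periodinane, CH2Cl2, 0 °C to rt
Reagents that add atoms: none
Why: Dess–Martin oxidation turns the primary alcohol into the aldehyde under non-basic conditions that spare ester and ketal, and the trans-dioxolane is the stable epimer so C5 is not at risk.

Step 3
Reactants: 3 methyl (4S,5S)-5-formyl-2,2-dimethyl-1,3-dioxolane-4-carboxylate; 4 methyl (2Z)-3-iodoprop-2-enoate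
Product: 7 methyl (3aR,7aR)-7-hydroxy-2,2-dimethyl-4-oxo-3a,4,7,7a-tetrahydro-1,3-benzodioxole-3a-carboxylate (mixture of C7 epimers), via (Z)-alkenylmagnesium chloride 5 (not isolated), via chloromagnesium alkoxide 6 (not isolated)
Conditions: 4, i-PrMgCl·LiCl, THF, −78 °C; then 3, −78 °C; then LiN(i-Pr)2, THF, −78 °C
Reagents that add atoms: none
Why: Iodine–magnesium exchange on the activated alkenyl iodide gives the (Z)-alkenyl Grignard reagent with retention, and its 1,2-addition to the aldehyde of 3 forms the C6–C7 bond (numbering of 7); LiN(i-Pr)2 then removes the dioxolane C–H next to the remaining ester, and the enolate acylates itself on the (Z)-enoate ester (or on the butenolide the alkoxide can form from it), which forms the C3a–C4 bond and expels methoxide. The closest known reaction types are the addition of ester-bearing alkenylmagnesium reagents to α-alkoxy aldehydes and the Dieckmann (intramolecular Claisen) cyclisation of a preformed ester enolate to a cyclic β-keto ester with a quaternary α-carbon. The six-membered ring closes in the 6-exo-trig mode, enolate carbon onto ester carbonyl, and the (Z)-alkene brought in by the reagent is what lets the chain reach. Quaternary C3a is controlled by the tether: the acylating carbon hangs from C7a, so only the cis-fused bicycle can form and the ester stays trans to that chain as in the tartrate; C7 arises with only modest 1,2-induction from C7a and is erased in step 4. The step needs the enolate to acylate faster than the dioxolane opens by β-elimination, and deprotonation at the dioxolane carbon only; the low temperature, the ring-bound β-oxygen and the lack of any other acidic C–H (the carbinol carbon carries an alkoxide) should secure this.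

Step 4
Reactants: 7 methyl (3aR,7aR)-7-hydroxy-2,2-dimethyl-4-oxo-3a,4,7,7a-tetrahydro-1,3-benzodioxole-3a-carboxylate
Product: 8 methyl (3aR,7aS)-2,2-dimethyl-4,7-dioxo-3a,4,7,7a-tetrahydro-1,3-benzodioxole-3a-carboxylate
Conditions: Dess–Martin periodinane, CH2Cl2, 0 °C
Reagents that add atoms: none
Why: Dess–Martin oxidation of the secondary allylic alcohol gives the enedione and removes the C7 stereocentre, so both epimers of 7 converge on one compound.

Step 5
Reactants: 8 methyl (3aR,7aS)-2,2-dimethyl-4,7-dioxo-3a,4,7,7a-tetrahydro-1,3-benzodioxole-3a-carboxylate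
Product: 10 (3aS,4S,7R,7aR)-3a-(hydroxymethyl)-2,2-dimethyl-3a,4,7,7a-tetrahydro-1,3-benzodioxole-4,7-diol, via diol ester 9 (not isolated)
Conditions: NaBH4, CeCl3·7H2O, MeOH, −78 °C; then LiBH4, THF, 0 °C to rt
Reagents that add atoms: none
Why: Luche reduction should reduce both enone carbonyls in 1,2-fashion with hydride entering from the convex face, anti to the dioxolane C–O bonds, which sets C4 (S) and C7 (R) with both hydroxyls cis to the ring oxygens, and LiBH4 then reduces the methyl ester to the primary alcohol.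

Step 6
Reactants: 10 (3aS,4S,7R,7aR)-3a-(hydroxymethyl)-2,2-dimethyl-3a,4,7,7a-tetrahydro-1,3-benzodioxole-4,7-diol
Product: 11 (3aS,4S,7R,7aR)-3a-{[tert-butyl(dimethyl)silyl]oxymethyl}-2,2-dimethyl-3a,4,7,7a-tetrahydro-1,3-benzodioxole-4,7-diol
Conditions: TBSCl (1.05 equiv), imidazole, DMF, 0 °C
Reagents that add atoms: tert-butyldimethylsilyl chloride, CC(C)(C)[Si](C)(C)Cl
Why: Silyl ether formation should select the primary hydroxyl over the two more hindered secondary allylic hydroxyls on steric grounds, and no stereocentre is involved.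

Step 7
Reactants: 11 (3aS,4S,7R,7aR)-3a-{[tert-butyl(dimethyl)silyl]oxymethyl}-2,2-dimethyl-3a,4,7,7a-tetrahydro-1,3-benzodioxole-4,7-diol
Product: 12 (3aS,4S,7R,7aR)-3a-{[tert-butyl(dimethyl)silyl]oxymethyl}-2,2-dimethyl-3a,4,7,7a-tetrahydro-1,3-benzodioxole-4,7-diyl dibenzoate
Conditions: BzCl, pyridine, DMAP (cat.), 0 °C to rt
Reagents that add atoms: benzoyl chloride, O=C(Cl)c1ccccc1
Why: DMAP-catalysed acylation esterifies both secondary alcohols at oxygen, so the configuration at C4 and C7 is retained.

Step 8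
Reactants: 12 (3aS,4S,7R,7aR)-3a-{[tert-butyl(dimethyl)silyl]oxymethyl}-2,2-dimethyl-3a,4,7,7a-tetrahydro-1,3-benzodioxole-4,7-diyl dibenzoate
Product: 13 (1R,4S,5R,6R)-5,6-dihydroxy-5-(hydroxymethyl)cyclohex-2-ene-1,4-diyl dibenzoate
Conditions: CF3CO2H/H2O (4:1), 0 °C to rt
Reagents that add atoms: none
Why: Acid-catalysed hydrolysis removes the isopropylidene ketal and the silyl ether while the benzoates survive aqueous acid, and no C–O bond at a stereocentre is broken.

Compound list
1 | dimethyl (4S,5S)-2,2-dimethyl-1,3-dioxolane-4,5-dicarboxylate | COC(=O)[C@H]1OC(C)(C)O[C@@H]1C(=O)OC | starting material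
2 | methyl (4S,5R)-5-(hydroxymethyl)-2,2-dimethyl-1,3-dioxolane-4-carboxylate | COC(=O)[C@H]1OC(C)(C)O[C@@H]1CO | intermediate
3 | methyl (4S,5S)-5-formyl-2,2-dimethyl-1,3-dioxolane-4-carboxylate | COC(=O)[C@H]1OC(C)(C)O[C@@H]1C=O | intermediate
4 | methyl (2Z)-3-iodoprop-2-enoate | COC(=O)/C=C\I | starting material
5 | (Z)-(3-methoxy-3-oxoprop-1-en-1-yl)magnesium chloride | COC(=O)/C=C\[Mg]Cl | intermediate
6 | chloromagnesium alkoxide of methyl (4S,5R)-5-[(2Z)-1-hydroxy-4-methoxy-4-oxobut-2-en-1-yl]-2,2-dimethyl-1,3-dioxolane-4-carboxylate (both carbinol epimers) | COC(=O)[C@H]1OC(C)(C)O[C@@H]1C(O[Mg]Cl)/C=C\C(=O)OC | intermediate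
7 | methyl (3aR,7aR)-7-hydroxy-2,2-dimethyl-4-oxo-3a,4,7,7a-tetrahydro-1,3-benzodioxole-3a-carboxylate (mixture of C7 epimers) | COC(=O)[C@@]12OC(C)(C)O[C@@H]1C(O)C=CC2=O | intermediate
8 | methyl (3aR,7aS)-2,2-dimethyl-4,7-dioxo-3a,4,7,7a-tetrahydro-1,3-benzodioxole-3a-carboxylate | COC(=O)[C@@]12OC(C)(C)O[C@@H]1C(=O)C=CC2=O | intermediate
9 | methyl (3aS,4S,7R,7aR)-4,7-dihydroxy-2,2-dimethyl-3a,4,7,7a-tetrahydro-1,3-benzodioxole-3a-carboxylate | COC(=O)[C@@]12OC(C)(C)O[C@@H]1[C@H](O)C=C[C@@H]2O | intermediate
10 | (3aS,4S,7R,7aR)-3a-(hydroxymethyl)-2,2-dimethyl-3a,4,7,7a-tetrahydro-1,3-benzodioxole-4,7-diol | OC[C@@]12OC(C)(C)O[C@@H]1[C@H](O)C=C[C@@H]2O | intermediate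
11 | (3aS,4S,7R,7aR)-3a-{[tert-butyl(dimethyl)silyl]oxymethyl}-2,2-dimethyl-3a,4,7,7a-tetrahydro-1,3-benzodioxole-4,7-diol | CC(C)(C)[Si](C)(C)OC[C@@]12OC(C)(C)O[C@@H]1[C@H](O)C=C[C@@H]2O | intermediate
12 | (3aS,4S,7R,7aR)-3a-{[tert-butyl(dimethyl)silyl]oxymethyl}-2,2-dimethyl-3a,4,7,7a-tetrahydro-1,3-benzodioxole-4,7-diyl dibenzoate | CC(C)(C)[Si](C)(C)OC[C@@]12OC(C)(C)O[C@@H]1[C@H](OC(=O)c3ccccc3)C=C[C@@H]2OC(=O)c4ccccc4 | intermediate
13 | (1R,4S,5R,6R)-5,6-dihydroxy-5-(hydroxymethyl)cyclohex-2-ene-1,4-diyl dibenzoate | O=C(O[C@H]1C=C[C@@H](OC(=O)c2ccccc2)[C@@H](O)[C@]1(O)CO)c1ccccc1 | target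

Total step count: 8. Longest linear sequence: 8 steps (1 to 13); 4 enters at step 3.

Steps most likely to fail

Step 3. The magnesium alkoxide may cyclise onto the (Z)-ester before the enolate is formed, and the base then removes the γ-proton of the butenolide in place of the dioxolane α-proton; the dioxolane enolate may also open by β-elimination before it acylates. The fallback is a stepwise variant that sets out from 3, caps the carbinol oxygen and makes the cis-alkene by semi-hydrogenation. The lithium acetylide of methyl propiolate (n-BuLi, THF, −78 °C) should add to 3 to give the propargylic alcohol methyl (4S,5R)-5-(1-hydroxy-4-methoxy-4-oxobut-2-yn-1-yl)-2,2-dimethyl-1,3-dioxolane-4-carboxylate F1. TBSOTf and 2,6-lutidine should give its silyl ether methyl (4S,5S)-5-[1-(tert-butyldimethylsilyloxy)-4-methoxy-4-oxobut-2-yn-1-yl]-2,2-dimethyl-1,3-dioxolane-4-carboxylate F2. H2 over Pd/CaCO3 poisoned with Pb(OAc)2 and quinoline should give the (Z)-enoate methyl (4S,5S)-5-[(2Z)-1-(tert-butyldimethylsilyloxy)-4-methoxy-4-oxobut-2-en-1-yl]-2,2-dimethyl-1,3-dioxolane-4-carboxylate F3, which cannot lactonise. LiN(i-Pr)2 (THF, −78 °C) should then effect the Dieckmann closure to methyl (3aR,7aR)-7-(tert-butyldimethylsilyloxy)-2,2-dimethyl-4-oxo-3a,4,7,7a-tetrahydro-1,3-benzodioxole-3a-carboxylate F4. HF·pyridine removes the silyl group and the route is rejoined at 7.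

Step 5. Hydride may attack C4, next to quaternary C3a, from the face syn to the dioxolane, and the base-sensitive enedione may be lost by conjugate reduction or by elimination towards a hydroxyquinone. The fallback replaces substrate control by catalyst control and sets out from 7. The major epimer of 7 with the C7 hydroxyl cis to the dioxolane oxygens (7R) is separated. Its C4 ketone is reduced with catecholborane and (R)-2-methyl-CBS-oxazaborolidine (toluene, −78 °C; quaternary C3a as the large group). This should give diol ester 9 without passing through the enedione, and the route is rejoined at 9, which is taken through the LiBH4 stage of step 5.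

Step 6. Site selectivity may be lost, with silylation of one of the allylic hydroxyls beside the primary one. The fallback changes the order so that no primary hydroxyl exists when the secondary ones are acylated, and sets out from 9, isolated after the NaBH4 stage of step 5. BzCl, pyridine and DMAP should give methyl (3aS,4S,7R,7aR)-4,7-bis(benzoyloxy)-2,2-dimethyl-3a,4,7,7a-tetrahydro-1,3-benzodioxole-3a-carboxylate F5. CF3CO2H/H2O should remove the ketal to give methyl (1R,2R,3R,6S)-3,6-bis(benzoyloxy)-1,2-dihydroxycyclohex-4-ene-1-carboxylate F6. BH3·SMe2 with catalytic NaBH4 (THF, 0 °C to rt) reduces an ester that carries an α-hydroxyl through a cyclic alkoxyborane and leaves benzoates alone. It should give 13, so the route is rejoined at the target.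

Further compounds
F1 | step 3 | methyl (4S,5R)-5-(1-hydroxy-4-methoxy-4-oxobut-2-yn-1-yl)-2,2-dimethyl-1,3-dioxolane-4-carboxylate | COC(=O)[C@H]1OC(C)(C)O[C@@H]1C(O)C#CC(=O)OC
F2 | step 3 | methyl (4S,5S)-5-[1-(tert-butyldimethylsilyloxy)-4-methoxy-4-oxobut-2-yn-1-yl]-2,2-dimethyl-1,3-dioxolane-4-carboxylate | COC(=O)[C@H]1OC(C)(C)O[C@@H]1C(O[Si](C)(C)C(C)(C)C)C#CC(=O)OC
F3 | step 3 | methyl (4S,5S)-5-[(2Z)-1-(tert-butyldimethylsilyloxy)-4-methoxy-4-oxobut-2-en-1-yl]-2,2-dimethyl-1,3-dioxolane-4-carboxylate | COC(=O)[C@H]1OC(C)(C)O[C@@H]1C(O[Si](C)(C)C(C)(C)C)/C=C\C(=O)OC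
F4 | step 3 | methyl (3aR,7aR)-7-(tert-butyldimethylsilyloxy)-2,2-dimethyl-4-oxo-3a,4,7,7a-tetrahydro-1,3-benzodioxole-3a-carboxylate | COC(=O)[C@@]12OC(C)(C)O[C@@H]1C(O[Si](C)(C)C(C)(C)C)C=CC2=O
F0 | step 5 | none | none
F5 | step 6 | methyl (3aS,4S,7R,7aR)-4,7-bis(benzoyloxy)-2,2-dimethyl-3a,4,7,7a-tetrahydro-1,3-benzodioxole-3a-carboxylate | COC(=O)[C@@]12OC(C)(C)O[C@@H]1[C@H](OC(=O)c3ccccc3)C=C[C@@H]2OC(=O)c4ccccc4
F6 | step 6 | methyl (1R,2R,3R,6S)-3,6-bis(benzoyloxy)-1,2-dihydroxycyclohex-4-ene-1-carboxylate | COC(=O)[C@@]1(O)[C@H](O)[C@H](OC(=O)c2ccccc2)C=C[C@@H]1OC(=O)c3ccccc3
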